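**The count.** The easy step is counting reagent. Substrate takes one to become intermediate A, A takes another to become target, and target takes one more to become over-reaction product. So A holds one reagent, target two and over-reaction product 3.

| flask | substrate | reagent | time | remark |
|---|---|---|---|---|
| maple | 0.10 M | 0.700 equiv | 2.0 h | everything together in a closed stirred flask, run for 2.0 h |
| birch | 0.10 M | 0.700 equiv (fed, over 1.60 h) | 2.0 h | all but reagent at the start; reagent goes in evenly over 1.60 h, the run ends at 2.0 h |
| larch | 0.10 M (fed, over 1.60 h) | 0.700 equiv | 2.0 h | a stirred flask in which substrate is dosed at a steady rate over 1.60 h without added volume, worked up at 2.0 h |
| oak | 0.10 M | 0.700 equiv |  | one stirred flow tank at steady state, fed with the mixture as stated, mean residence time 2.0 h |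

- the set-up with the highest amount of target at the outlet or at the end, in percent of the substrate put in ("none" if the first two lie within 2 percentage points) (maple / birch / larch / oak / none)
- amount of target at the outlet or at the end, in percent of the substrate put in, maple
- amount of target at the outlet or at the end, in percent of the substrate put in, birch
- amount of target at the outlet or at the end, in percent of the substrate put in, larch
- amount of target at the outlet or at the end, in percent of the substrate put in, oak

- a species is counted by the substrate in it: one homo dimer counts as two
- where a step has two of a species, its rate is k times that concentration squared, and two are used at each turn
- the stated concentrations are those of everything mixed, before any reaction; amounts are the same in each set-up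
- the feed brings no volume worth counting
- run time (maple): 2.0 h

    substrate + reagent → intermediate A (k1 = 0.023 /M/s)
    reagent + intermediate A → target (k2 = 0.053 /M/s)
    substrate ⇌ intermediate B (K3 = 0.70, k3 = 2.0 × 10⁻⁴ /s)
    intermediate B → side product (k4 = 0.0018 /s)
    reagent + target → over-reaction product (k5 = 0.076 /M/s)
    2 substrate → homo dimer (k6 = 8.8 × 10⁻⁴ /M/s)

**Bench rule.** Two reagent per target, so 0.700 equiv promises 0.350 of the charge as target. A ratio of given constants shows where this stops. The constant that takes target on, 0.076 /M/s, is larger than the one that makes it, 0.053 /M/s. Call 0.697 the target cap, the ratio of target to intermediate A at which target stops gaining; both steps carry reagent, so its level cancels. It is a selectivity factor.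

**Going round.** Take maple and spend the reagent with no over-reaction, target standing at the cap. The fractions of the charge then give target 0.204. Now put that back. Loss of target climbs from nothing towards its making, so I take about half of what is made to go on, and then over-reaction product equals target. Target then costs 5 reagent instead of two, two for itself and 3 for its over-reaction product, and maple gives 10.9%.

My guess for the slow set-ups is twice that over-reaction per target, which adds 3 more reagent per target and gives 0.0742 of the charge: birch 7.42%, larch 7.42%, oak 7.42%. That puts maple ahead of the others.

**The forecast.** It names maple, with 10% there, 7% for birch, 7% for larch and 4.5% for oak: “the batch does best because it spends the reagent fast”. My oak figure stands higher than the forecast's.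

**The flask.** Maple gives 10.5%, birch 6.33%, larch 4.37% and oak 4.53%, so the best is maple.

**What held.** Removing over-reaction lifts maple's target from 10.5% to 25.3%. Yet maple's target over intermediate A reads 0.519, below the cap, so target was still gaining as reagent fell to 0.00676% of its charge at 1.00 h. Birch passes the cap: at the end of the feed, 1.60 h, the same ratio reads 0.768. With reagent still at 12.7% of its charge, birch's target falls from 6.76% to 6.33% at 2.00 h.

The numbers of this flask are made up.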